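**Retrosynthetic overview**

1. The target is the C10 ester of a 10-hydroxy-12-oxocedr-8-en-15-oic acid (cedrane numbering: C1 quaternary bridgehead, C2 CH–CHO, C5 ring-fusion CH, C6 CMe2, C7 bridgehead CH, C8=C9 enoic acid, C10 CH–O, C11 CH2 bridge, C12 CHO, C15 CO2H). The C10–O acyl bond is made late (Yamaguchi) with a Wittig-derived (9Z)-16-silyloxyhexadec-9-enoic acid, and one acidic operation then releases CHO, CO2H and OH.
2. Key disconnection C5–C6: an MHAT-triggered 5-exo-trig radical cyclisation of a spiro[4.5]decatriene closes ring C (C1–C5–C6–C7–C11). It converts the spirocycle into the bridged bicyclo[3.2.1]octene of the cedrene core, creates the quaternary C6 and sets C5.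
3. Enabling feature: on cyclohexene ring A the isopropenyl group on C7 and the cyclopentene carbon C5 on spiro carbon C1 are cis and 1,3-related through the C11 methylene. The tertiary C6 radical therefore sits five atoms (C6–C7–C11–C1–C5) from the C4=C5 bond of ring B and can reach C5 only from the face that gives the cis ring fusion.
4. This cis array (C10–O, C7–isopropenyl, C1–C5) and the C1/C2 relationship come from one endo Diels–Alder reaction (ring A; bonds C1–C10 and C7–C11) between a 1-alkoxy-3-carboxy triene and a chiral α-methylene cyclopentenone. A reductive 1,3-transposition then moves the ring-B alkene to C4=C5.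
5. Ring order: ring B (from (R)-4-silyloxycyclopentenone, C12 carried as a dioxolane) → ring A (Diels–Alder) → ring C (radical closure of C5–C6).

Key step: step 11

Remark: positions are given in cedrane numbering as defined above; the C2–CHO configuration of the target is taken to be the thermodynamically preferred one (formyl group anti to the C10 acyloxy group on ring B), so C12 is carried as an acetal and released last.

**Route**

Step 1
Reactants: 1 4-methoxybenzyl alcohol
Product: 4 4-methoxybenzyl ethynyl ether, via dichlorovinyl ether 2 (not isolated), via lithium alkynyl ether 3 (not isolated)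
Conditions: KH, THF, 0 °C; Cl2C=CHCl, −50 → 22 °C; n-BuLi (2.4 equiv), −78 °C; MeOH, −78 °C
Reagents that add atoms: trichloroethylene, ClC=C(Cl)Cl
Why: Alkoxide addition to trichloroethylene (through dichloroacetylene) should give the (E)-dichlorovinyl ether, and n-BuLi then effects elimination and lithium–chlorine exchange to the lithium alkynyl ether, which is protonated cold (the alkoxide/trichloroethylene route to ynol ethers); no stereocentre is formed.

Step 2
Reactants: 5 methacrolein
Product: 6 1,1-dibromo-3-methylbuta-1,3-diene
Conditions: CBr4, PPh3, CH2Cl2, 0 °C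
Reagents that add atoms: carbon tetrabromide, BrC(Br)(Br)Br
Why: Ramirez (Corey–Fuchs-type) gem-dibromo-olefination of the aldehyde by the CBr4/PPh3 ylide follows a Wittig mechanism and leaves the 1,1-disubstituted alkene untouched.

Step 3
Reactants: 4 4-methoxybenzyl ethynyl ether; 6 1,1-dibromo-3-methylbuta-1,3-diene
Product: 8 (1E,3Z)-3-bromo-1-(4-methoxybenzyloxy)-5-methylhexa-1,3,5-triene, via alkenylzirconocene 7 (not isolated)
Conditions: Cp2Zr(H)Cl, THF, 22 °C; then 6, ZnCl2, PdCl2(DPEphos) (5 mol %), THF, 0 → 22 °C
Reagents that add atoms: none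
Why: syn-Hydrozirconation places zirconium on the terminal alkyne carbon and gives the (E)-alkoxyvinyl metal, and the Negishi coupling of 1,1-dibromoalkenes is selective for the bromide trans to the substituent, which should fix the (1E,3Z) geometry that later puts the isopropenyl group in the "outside" position of the diene.

Step 4
Reactants: 8 (1E,3Z)-3-bromo-1-(4-methoxybenzyloxy)-5-methylhexa-1,3,5-triene
Product: 10 tert-butyl (2Z)-2-[(E)-2-(4-methoxybenzyloxy)ethenyl]-4-methylpenta-2,4-dienoate, via dienyllithium 9 (not isolated)
Conditions: t-BuLi (2 equiv), Et2O, −78 °C; Boc2O, −78 → 0 °C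
Reagents that add atoms: di-tert-butyl dicarbonate, CC(C)(C)OC(=O)OC(=O)OC(C)(C)C
Why: Bromine–lithium exchange at −78 °C is faster than deprotonation and retains the alkene geometry, and acylation of the alkenyllithium by Boc2O should give the tert-butyl ester directly.

Step 5
Reactants: 11 (4R)-4-(tert-butyldimethylsilyloxy)cyclopent-2-en-1-one
Product: 12 (3R,4R)-4-(tert-butyldimethylsilyloxy)-3-(1,3-dioxolan-2-yl)cyclopentan-1-one
Conditions: 1,3-dioxolane (solvent), Ph2CO (20 mol %), hν (350 nm), 22 °C
Reagents that add atoms: 1,3-dioxolane, C1COCO1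
Why: Benzophenone-sensitised hydrogen abstraction gives the nucleophilic 2-dioxolanyl radical, which adds to the enone β-carbon (radical conjugate addition of a masked formyl group) anti to the bulky silyloxy group, so the new centre should be trans to OTBS.

Step 6
Reactants: 12 (3R,4R)-4-(tert-butyldimethylsilyloxy)-3-(1,3-dioxolan-2-yl)cyclopentan-1-one
Product: 13 (4R)-4-(1,3-dioxolan-2-yl)cyclopent-2-en-1-one
Conditions: DBU, CH2Cl2, 0 °C
Reagents that add atoms: none
Why: E1cB elimination of the β-silyloxy group from the ketone enolate forms the enone and leaves the dioxolanyl-bearing centre (the future C2) untouched.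

Step 7
Reactants: 13 (4R)-4-(1,3-dioxolan-2-yl)cyclopent-2-en-1-one
Product: 16 (4S)-4-(1,3-dioxolan-2-yl)-5-methylidenecyclopent-2-en-1-one, via Mannich base 14 (not isolated), via ammonium iodide 15 (not isolated)
Conditions: LiN(SiMe3)2, THF, −78 °C; CH2=NMe2+ I−, −78 → 0 °C; MeI, CH2Cl2, 22 °C; aq NaHCO3, CH2Cl2, 22 °C
Reagents that add atoms: Eschenmoser's salt (N,N-dimethylmethyleneiminium iodide), C=[N+](C)C.[I-]
Why: Kinetic deprotonation of the enone is possible only at the α'-carbon, and Mannich reaction with Eschenmoser's salt followed by elimination of the quaternised amine installs the exocyclic methylene (α-methylenation); the temporary centre is destroyed and the γ-centre is not enolised under these conditions.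

Step 8
Reactants: 10 tert-butyl (2Z)-2-[(E)-2-(4-methoxybenzyloxy)ethenyl]-4-methylpenta-2,4-dienoate; 16 (4S)-4-(1,3-dioxolan-2-yl)-5-methylidenecyclopent-2-en-1-one
Product: 17 spiro[4.5]decadienone Diels–Alder adduct (endo)
Conditions: Me2AlCl (0.3 equiv), CH2Cl2, −78 → −40 °C
Reagents that add atoms: none
Why: In this Lewis-acid-catalysed normal-demand Diels–Alder reaction the "ortho" rule of the 1-alkoxy group and the "para" rule of the 2-ester both join C10 to C1 and C7 to C11, the diene adds to the methylene face anti to the dioxolanyl group (sets C1 relative to C2), and the endo ring-B carbonyl together with the (E,E) "outside" OPMB and isopropenyl groups should set C10 and C7 cis to each other and to C5.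

Step 9
Reactants: 17 spiro[4.5]decadienone Diels–Alder adduct (endo)
Product: 18 C5 tosylhydrazone of 17
Conditions: TsNHNH2, EtOH, 40 °C
Reagents that add atoms: 4-methylbenzenesulfonohydrazide, Cc1ccc(cc1)S(=O)(=O)NN
Why: Condensation of the only ketone with the sulfonyl hydrazide gives the hydrazone, the tert-butyl enoate and the acetal being inert.

Step 10
Reactants: 18 C5 tosylhydrazone of 17
Product: 21 spiro triene with the ring-B alkene at C4=C5, via allylic hydrazide 19 (not isolated), via allylic diazene 20 (not isolated)
Conditions: catecholborane, CHCl3, 0 °C; then NaOAc·3H2O, CHCl3, reflux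
Reagents that add atoms: none
Why: 1,2-Reduction of the conjugated tosylhydrazone, loss of sulfinate and retro-ene loss of N2 from the allylic diazene (reductive 1,3-transposition) deliver hydrogen to C3 and move the double bond to C4=C5 while removing the oxygen; no stereocentre of the product is created.

Step 11
Reactants: 21 spiro triene with the ring-B alkene at C4=C5
Product: 22 tert-butyl 10-(4-methoxybenzyloxy)-12,12-(ethylenedioxy)cedr-8-en-15-oate
Conditions: Mn(dpm)3 (10 mol %), PhSiH3 (1.5 equiv), t-BuOOH (1.5 equiv), degassed i-PrOH (5 mM), 22 °C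
Reagents that add atoms: none
Why: The Mn–H species formed from Mn(dpm)3 and PhSiH3 transfers a hydrogen atom to the CH2 terminus of the 1,1-disubstituted isopropenyl group (Mukaiyama-type MHAT), the tertiary C6 radical adds to C5 of the ring-B alkene, and the secondary C4 radical is reduced by a second hydrogen-atom transfer. The closest known reaction type is the MHAT-initiated reductive (hydrogenative) cyclisation of 1,6-dienes, that is, a hex-5-enyl cyclisation of a tertiary radical. Ring C (C1–C5–C6–C7–C11) closes in the 5-exo-trig mode, 6-endo attack at C4 being slower and geometrically remote. C5 is set by the tether: C6 is held on the C11 face of ring B through C7–C11–C1, so the new bond forms on that face and the C5 hydrogen ends cis to C10 (cis ring fusion, as in the target), while C6 becomes quaternary but is not stereogenic and C1, C2, C7 and C10 are untouched. The step needs HAT to the 1,1-disubstituted alkene rather than to the cyclopentene or the electron-poor enoate, and ring closure faster than reduction of the tertiary radical; the higher HAT reactivity of 1,1-disubstituted alkenes, the cis-1,3 (diaxial-capable) placement of isopropenyl and C5 on ring A, and high dilution with limited silane should secure this.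

Step 12
Reactants: 22 tert-butyl 10-(4-methoxybenzyloxy)-12,12-(ethylenedioxy)cedr-8-en-15-oate
Product: 23 tert-butyl 10-hydroxy-12,12-(ethylenedioxy)cedr-8-en-15-oate
Conditions: DDQ, CH2Cl2/pH 7 buffer, 0 °C
Reagents that add atoms: none
Why: Oxidative cleavage of the electron-rich 4-methoxybenzyl ether by DDQ (electron transfer, hydride loss, hydrolysis of the oxocarbenium ion) should leave acetal, tert-butyl ester and enoate untouched and does not affect the C10 configuration.

Step 13
Reactants: 24 9-bromononanoic acid
Product: 25 (8-carboxyoctyl)triphenylphosphonium bromide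
Conditions: PPh3, MeCN, reflux
Reagents that add atoms: triphenylphosphine, c1ccc(cc1)P(c1ccccc1)c1ccccc1
Why: SN2 alkylation of the phosphine by the primary bromide gives the phosphonium salt.

Step 14
Reactants: 26 heptane-1,7-diol
Product: 27 7-(tert-butyldimethylsilyloxy)heptan-1-ol
Conditions: NaH (1 equiv), THF, 22 °C; TBSCl (1 equiv)
Reagents that add atoms: tert-butyldimethylsilyl chloride, CC(C)(C)[Si](C)(C)Cl
Why: Monosilylation of the symmetrical diol through its monosodium alkoxide (silyl ether formation) should favour the mono-ether.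

Step 15
Reactants: 27 7-(tert-butyldimethylsilyloxy)heptan-1-ol
Product: 28 7-(tert-butyldimethylsilyloxy)heptanal
Conditions: TEMPO (10 mol %), PhI(OAc)2, CH2Cl2, 22 °C
Reagents that add atoms: none
Why: Oxoammonium (TEMPO) oxidation stops at the aldehyde and tolerates the silyl ether.

Step 16
Reactants: 25 (8-carboxyoctyl)triphenylphosphonium bromide; 28 7-(tert-butyldimethylsilyloxy)heptanal
Product: 29 (9Z)-16-(tert-butyldimethylsilyloxy)hexadec-9-enoic acid
Conditions: NaN(SiMe3)2 (2.1 equiv), THF, 0 °C; then 28, −78 → 22 °C; aq citric acid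
Reagents that add atoms: none
Why: Salt-free Wittig olefination of the non-stabilised ylide (as its carboxylate) proceeds through a kinetically formed cis-oxaphosphetane and should give the (Z)-alkene.

Step 17
Reactants: 29 (9Z)-16-(tert-butyldimethylsilyloxy)hexadec-9-enoic acid; 23 tert-butyl 10-hydroxy-12,12-(ethylenedioxy)cedr-8-en-15-oate
Product: 31 fully protected C10 ester, via mixed anhydride 30 (not isolated)
Conditions: 2,4,6-trichlorobenzoyl chloride, Et3N, THF, 22 °C; then 23, DMAP, toluene, 40 °C
Reagents that add atoms: none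
Why: In the Yamaguchi esterification DMAP converts the mixed anhydride into an acylpyridinium ion reactive enough for the hindered allylic C10–OH, and no bond to C10 is broken, so its configuration is retained.

Step 18
Reactants: 31 fully protected C10 ester
Product: 32 CNP0214056.2 (target)
Conditions: aqueous CF3CO2H in CH2Cl2, 0 → 22 °C; then aq NaHCO3
Reagents that add atoms: water, O
Why: Aqueous trifluoroacetic acid should remove the three acid-labile groups in one operation (loss of isobutene from the tert-butyl ester, hydrolysis of the dioxolane to the aldehyde, solvolysis of the primary silyl ether); the allylic ester should not ionise because the cation would be destabilised by the C8 carboxyl group, and the C2 aldehyde epimer required is the thermodynamically preferred one.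

**Compound list**

1 | 4-methoxybenzyl alcohol | COc1ccc(CO)cc1 | starting material
2 | (E)-1,2-dichlorovinyl 4-methoxybenzyl ether | COc1ccc(CO/C(Cl)=C\Cl)cc1 | intermediate
3 | lithium [(4-methoxybenzyl)oxy]ethynide | COc1ccc(COC#C[Li])cc1 | intermediate
4 | 4-methoxybenzyl ethynyl ether | COc1ccc(COC#C)cc1 | intermediate
5 | methacrolein (2-methylprop-2-enal) | CC(=C)C=O | starting material
6 | 1,1-dibromo-3-methylbuta-1,3-diene | CC(=C)C=C(Br)Br | intermediate
7 | chlorobis(cyclopentadienyl)[(E)-2-(4-methoxybenzyloxy)ethenyl]zirconium | COc1ccc(CO/C=C/[Zr](Cl)(C2C=CC=C2)C2C=CC=C2)cc1 | intermediate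
8 | (1E,3Z)-3-bromo-1-(4-methoxybenzyloxy)-5-methylhexa-1,3,5-triene | C=C(C)/C=C(Br)/C=C/OCc1ccc(OC)cc1 | intermediate
9 | 3-lithio analogue of 8 (lithium in place of bromine, alkene geometry retained) | C=C(C)/C=C([Li])/C=C/OCc1ccc(OC)cc1 | intermediate
10 | tert-butyl (2Z)-2-[(E)-2-(4-methoxybenzyloxy)ethenyl]-4-methylpenta-2,4-dienoate | C=C(C)/C=C(/C=C/OCc1ccc(OC)cc1)C(=O)OC(C)(C)C | intermediate
11 | (4R)-4-(tert-butyldimethylsilyloxy)cyclopent-2-en-1-one | O=C1C=C[C@H](O[Si](C)(C)C(C)(C)C)C1 | starting material
12 | (3R,4R)-4-(tert-butyldimethylsilyloxy)-3-(1,3-dioxolan-2-yl)cyclopentan-1-one (3,4-trans) | O=C1C[C@@H](C2OCCO2)[C@H](O[Si](C)(C)C(C)(C)C)C1 | intermediate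
13 | (4R)-4-(1,3-dioxolan-2-yl)cyclopent-2-en-1-one | O=C1C=C[C@H](C2OCCO2)C1 | intermediate
14 | (4S,5S)-5-[(dimethylamino)methyl]-4-(1,3-dioxolan-2-yl)cyclopent-2-en-1-one (4,5-trans) | CN(C)C[C@H]1C(=O)C=C[C@@H]1C1OCCO1 | intermediate
15 | N-methyl quaternary ammonium iodide of 14 | C[N+](C)(C)C[C@H]1C(=O)C=C[C@@H]1C1OCCO1.[I-] | intermediate
16 | (4S)-4-(1,3-dioxolan-2-yl)-5-methylidenecyclopent-2-en-1-one | C=C1C(=O)C=C[C@@H]1C1OCCO1 | intermediate
17 | tert-butyl 4-(1,3-dioxolan-2-yl)-6-(4-methoxybenzyloxy)-1-oxo-9-(prop-1-en-2-yl)spiro[4.5]deca-2,7-diene-8-carboxylate; endo adduct: on the cyclohexene the PMB-oxy group (C10), the isopropenyl group (C7) and the ring-B carbonyl carbon (C5) are mutually cis, and C10 lies on the ring-B face opposite the dioxolanyl group | C=C(C)[C@H]1C[C@@]2([C@@H](OCc3ccc(OC)cc3)C=C1C(=O)OC(C)(C)C)[C@@H](C4OCCO4)C=CC2=O | intermediate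
18 | C5 tosylhydrazone of 17 (N–N bond anti to the spiro carbon) | C=C(C)[C@H]1C[C@@]2([C@@H](OCc3ccc(OC)cc3)C=C1C(=O)OC(C)(C)C)[C@@H](C4OCCO4)C=C/C2=N\NS(=O)(=O)c5ccc(C)cc5 | intermediate
19 | allylic N'-tosylhydrazide from 1,2-reduction of 18 (C5–NH–NHTs, C3=C4 retained; drawn with the C5 hydrogen on the C11 face, the centre is erased in the next event) | C=C(C)[C@H]1C[C@@]2([C@@H](OCc3ccc(OC)cc3)C=C1C(=O)OC(C)(C)C)[C@@H](C4OCCO4)C=C[C@@H]2NNS(=O)(=O)c5ccc(C)cc5 | intermediate
20 | allylic diazene (C5–N=NH) formed from 19 by loss of sulfinate | C=C(C)[C@H]1C[C@@]2([C@@H](OCc3ccc(OC)cc3)C=C1C(=O)OC(C)(C)C)[C@@H](C4OCCO4)C=C[C@@H]2N=N | intermediate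
21 | spiro triene: as 17 but ring B is a cyclopentene with C4=C5 and no carbonyl (C2 dioxolanyl; ring A with C8 tert-butyl ester, C10 OPMB, C7 isopropenyl; stereocentres as in 17) | C=C(C)[C@H]1C[C@@]2([C@@H](OCc3ccc(OC)cc3)C=C1C(=O)OC(C)(C)C)[C@@H](C4OCCO4)CC=C2 | intermediate
22 | tert-butyl 10-(4-methoxybenzyloxy)-12,12-(ethylenedioxy)cedr-8-en-15-oate (tricyclic core, all configurations as in the target) | CC1(C)[C@H]2C[C@@]3([C@@H](OCc4ccc(OC)cc4)C=C2C(=O)OC(C)(C)C)[C@@H](C5OCCO5)CC[C@@H]13 | intermediate
23 | tert-butyl 10-hydroxy-12,12-(ethylenedioxy)cedr-8-en-15-oate | CC1(C)[C@H]2C[C@@]3([C@@H](O)C=C2C(=O)OC(C)(C)C)[C@@H](C4OCCO4)CC[C@@H]13 | intermediate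
24 | 9-bromononanoic acid | OC(=O)CCCCCCCCBr | starting material
25 | (8-carboxyoctyl)triphenylphosphonium bromide | OC(=O)CCCCCCCC[P+](c1ccccc1)(c1ccccc1)c1ccccc1.[Br-] | intermediate
26 | heptane-1,7-diol | OCCCCCCCO | starting material
27 | 7-(tert-butyldimethylsilyloxy)heptan-1-ol | CC(C)(C)[Si](C)(C)OCCCCCCCO | intermediate
28 | 7-(tert-butyldimethylsilyloxy)heptanal | CC(C)(C)[Si](C)(C)OCCCCCCC=O | intermediate
29 | (9Z)-16-(tert-butyldimethylsilyloxy)hexadec-9-enoic acid | CC(C)(C)[Si](C)(C)OCCCCCC/C=C\CCCCCCCC(=O)O | intermediate
30 | mixed anhydride of 29 with 2,4,6-trichlorobenzoic acid | CC(C)(C)[Si](C)(C)OCCCCCC/C=C\CCCCCCCC(=O)OC(=O)c1c(Cl)cc(Cl)cc1Cl | intermediate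
31 | fully protected ester: 23 acylated at O10 by 29 (C15 tert-butyl ester, C12 dioxolane, chain O-TBS) | CC1(C)[C@H]2C[C@@]3([C@@H](OC(=O)CCCCCCC/C=C\CCCCCCO[Si](C)(C)C(C)(C)C)C=C2C(=O)OC(C)(C)C)[C@@H](C4OCCO4)CC[C@@H]13 | intermediate
32 | CNP0214056.2: 10-O-[(9Z)-16-hydroxyhexadec-9-enoyl] ester of 10-hydroxy-12-oxocedr-8-en-15-oic acid | CC1(C)[C@H]2C[C@@]3([C@@H](OC(=O)CCCCCCC/C=C\CCCCCCO)C=C2C(=O)O)[C@@H](C=O)CC[C@@H]13 | target

**Step count and risks**

Total step count: 18.
Longest linear sequence: 10 steps (1, 3, 4, 8, 9, 10, 11, 12, 17, 18; the sequence 5, 6, 7, 8, 9, 10, 11, 12, 17, 18 is equally long).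

Three steps most likely to fail:

Step 11. The tertiary C6 radical may be reduced by a second hydrogen-atom transfer, or the isopropenyl double bond may migrate into conjugation, before ring closure, because the reactive conformer of ring A must carry both partners axial. The fallback sets out from 21 and returns at 22. The radical is instead generated in a silane chain process under slow-addition conditions. Cobalt-catalysed Markovnikov MHAT hydrochlorination of the isopropenyl group (Co(BF4)2·6H2O with a salen-type ligand, TsCl, PhSiH3, t-BuOOH, EtOH) should give the tertiary chloride F1. Slow addition of (Me3Si)3SiH with AIBN in toluene at 80 °C then keeps the hydrogen-donor concentration low, so that the 5-exo-trig closure onto C5 precedes reduction and delivers 22.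

Step 8. The ester-deactivated diene may react too slowly, so that stepwise Michael-type addition with loss of endo control, hetero-Diels–Alder consumption of the enol ether by the enone, or oligomerisation of the dienone competes. The fallback sets out from 8 and 16 and returns at 17. The more electron-rich, ester-free bromotriene 8 is used as the diene under the same catalysis and should give the bromo spiro adduct F2 with the same regio- and endo preferences. The C15 carboxyl is then introduced by palladium-catalysed hydroxycarbonylation of the vinyl bromide (Pd(OAc)2, dppf, CO, H2O, Et3N, DMF) to give the carboxylic acid F3, which is esterified with Boc2O/DMAP in t-BuOH to give 17.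

Step 18. The simultaneous acidolysis may stall at the hindered acetal, or the strong protic acid may trifluoroacetylate the primary alcohol and erode the allylic ester or the Z-alkene. The fallback sets out from 31 and returns at 32. Unmasking is staged under aprotic conditions: TMSOTf/2,6-lutidine in CH2Cl2, followed by aqueous work-up, should cleave the dioxolane and the tert-butyl ester (through its silyl ester) to give the silyl-protected aldehyde acid F4. HF·pyridine in THF then removes the silyl ether to give 32.

Further compounds
F1 | step 11 | tertiary chloride: 21 with the isopropenyl group converted into a 2-chloropropan-2-yl group | CC(C)(Cl)[C@H]1C[C@@]2([C@@H](OCc3ccc(OC)cc3)C=C1C(=O)OC(C)(C)C)[C@@H](C4OCCO4)CC=C2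
F2 | step 8 | bromo spiro adduct: 17 with bromine in place of the tert-butoxycarbonyl group at C8 | C=C(C)[C@H]1C[C@@]2([C@@H](OCc3ccc(OC)cc3)C=C1Br)[C@@H](C4OCCO4)C=CC2=O
F3 | step 8 | carboxylic acid corresponding to 17 (C15 CO2H) | C=C(C)[C@H]1C[C@@]2([C@@H](OCc3ccc(OC)cc3)C=C1C(=O)O)[C@@H](C4OCCO4)C=CC2=O
F4 | step 18 | silyl-protected aldehyde acid: 32 with the chain hydroxyl as its tert-butyldimethylsilyl ether | CC1(C)[C@H]2C[C@@]3([C@@H](OC(=O)CCCCCCC/C=C\CCCCCCO[Si](C)(C)C(C)(C)C)C=C2C(=O)O)[C@@H](C=O)CC[C@@H]13
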